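## Retrosynthetic overview
1. The last step is a functional-group change only: the allylic alcohol of the target comes from a methyl enoate (i-Bu2AlH).
2. The key disconnection is C7–C8 (C7 = carbinol carbon, C8 = methyl-bearing carbon). The carbonyl carbon of veratraldehyde is joined to a 1-(aryloxy)ethyl carbanion equivalent. This equivalent is the acetal-level carbon of an α-chloro ether, turned from electrophile into nucleophile as a chiral alkylchromium. The aryl ether C–O bond is already in place, and both stereocentres arise in this one step.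
3. The α-chloro ether comes from HCl and an aryl vinyl ether, which comes from methyl sinapate and vinyl acetate (O-vinylation).
4. Methyl sinapate comes from syringaldehyde and a stabilised ylide (Wittig).
5. No ring is formed: ring A (veratraldehyde) and ring B (syringaldehyde) are bought.

Assumption: the (S,S) ligand is written as the one that gives the (1R,2S) series. The sense of induction of this new step must be checked on the first run, and the mirror-image ligand is used if it proves opposite.

## Route

Step 1
Reactants: 1 syringaldehyde (4-hydroxy-3,5-dimethoxybenzaldehyde); 2 methyl (triphenylphosphoranylidene)acetate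
Product: 3 methyl (E)-3-(4-hydroxy-3,5-dimethoxyphenyl)prop-2-enoate (methyl sinapate)
Conditions: 2 (1.2 equiv), toluene, 110 °C
Reagents that add atoms: methyl (triphenylphosphoranylidene)acetate (2), COC(=O)C=P(c1ccccc1)(c1ccccc1)c1ccccc1
Why: Wittig olefination with an ester-stabilised ylide gives the E-enoate selectively and tolerates the free phenol; no stereocentre is formed.

Step 2
Reactants: 3 methyl sinapate; 4 vinyl acetate
Product: 5 methyl (E)-3-[4-(ethenyloxy)-3,5-dimethoxyphenyl]prop-2-enoate
Conditions: 4 (5 equiv), [Ir(cod)Cl]2 (2 mol %), Na2CO3 (1.0 equiv), toluene, 100 °C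
Reagents that add atoms: vinyl acetate (4), C=COC(C)=O
Why: In this iridium-catalysed transvinylation the iridium phenoxide adds across coordinated vinyl acetate and β-acetoxy elimination releases the aryl vinyl ether, while Na2CO3 takes up the acetic acid so that it cannot add back; no stereocentre is formed.

Step 3
Reactants: 5 aryl vinyl ether (1.3 equiv); 6 veratraldehyde (3,4-dimethoxybenzaldehyde, 1.0 equiv)
Product: 10 methyl (E)-3-(4-{[(1R,2S)-1-(3,4-dimethoxyphenyl)-1-hydroxypropan-2-yl]oxy}-3,5-dimethoxyphenyl)prop-2-enoate, via chloro ether 7 (not isolated), via organochromium 8 (not isolated), via silyl ether 9 (not isolated)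
Conditions: HCl (4 M in dioxane, 0.98 equiv relative to 5), CH2Cl2, −20 °C; then 6, CrCl2 (15 mol %), bis[2-((4S)-4-isopropyl-4,5-dihydro-1,3-oxazol-2-yl)phenyl]amine [(S,S)-iPr-BOPA, 18 mol %], i-Pr2NEt (18 mol %), Mn powder (3 equiv), Me3SiCl (1.5 equiv), THF, 0 °C to rt; then citric acid, MeOH/H2O, rt
Reagents that add atoms: none
Why: Proposed new method: HCl adds to 5 in the Markovnikov sense to give the acetal-level chloride 7, whose carbon is a natural electrophile; the strongly reducing N-ligated divalent chromium abstracts this activated chlorine, a second divalent chromium traps the planar α-aryloxy radical, and the trivalent alkylchromium 8 is a 1-aryloxyethyl carbanion equivalent that adds to the aldehyde of 6 and ignores the enoate, with Me3SiCl and Mn turning the metal over; because the Cr–C bond of an oxygen-stabilised alkyl homolyses reversibly, the two C8 epimers of 8 interconvert and the chiral ligand selects one (enantioconvergent); the tridentate ligand, alkyl, chloride and bound aldehyde fill all six sites, so the aryloxy oxygens cannot chelate, and the four-centre transition state places C8–OAr anti to C=O and the aldehyde aryl group next to C8–H, which gives the erythro (1R,2S) product by attack on the Si face of 6; the closest known reaction types are the catalytic asymmetric Nozaki–Hiyama–Kishi reaction and the CrCl2-mediated addition of α-chloro sulfides (α-thioalkylchromium reagents) to aldehydes.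

Step 4
Reactants: 10 erythro hydroxy enoate
Product: 11 (1R,2S)-1-(3,4-dimethoxyphenyl)-2-{4-[(E)-3-hydroxyprop-1-enyl]-2,6-dimethoxyphenoxy}propan-1-ol (target)
Conditions: i-Bu2AlH (4 equiv), CH2Cl2, −78 °C to −20 °C; aq potassium sodium tartrate
Reagents that add atoms: none
Why: The 1,2-selective reduction of the enoate by i-Bu2AlH gives the E-allylic alcohol, with the C7 hydroxyl carried as its aluminium alkoxide, and neither stereocentre nor the alkene geometry is touched at low temperature.

## Compound list
1 | syringaldehyde (4-hydroxy-3,5-dimethoxybenzaldehyde) | COc1cc(C=O)cc(OC)c1O | starting material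
2 | methyl (triphenylphosphoranylidene)acetate | COC(=O)C=P(c1ccccc1)(c1ccccc1)c1ccccc1 | starting material
3 | methyl (E)-3-(4-hydroxy-3,5-dimethoxyphenyl)prop-2-enoate (methyl sinapate) | COC(=O)/C=C/c1cc(OC)c(O)c(OC)c1 | intermediate
4 | vinyl acetate | C=COC(C)=O | starting material
5 | methyl (E)-3-[4-(ethenyloxy)-3,5-dimethoxyphenyl]prop-2-enoate | C=COc1c(OC)cc(/C=C/C(=O)OC)cc1OC | intermediate
6 | veratraldehyde (3,4-dimethoxybenzaldehyde) | COc1ccc(C=O)cc1OC | starting material
7 | methyl (E)-3-[4-(1-chloroethoxy)-3,5-dimethoxyphenyl]prop-2-enoate, racemic | CC(Cl)Oc1c(OC)cc(/C=C/C(=O)OC)cc1OC | intermediate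
8 | 1-(aryloxy)ethylchromium species of trivalent chromium, aryl = 2,6-dimethoxy-4-[(E)-2-(methoxycarbonyl)ethenyl]phenyl; drawn as the ligand-free dichloride (the N,N,N ligand takes the place of one chloride); configurationally labile at carbon | CC([Cr](Cl)Cl)Oc1c(OC)cc(/C=C/C(=O)OC)cc1OC | intermediate
9 | trimethylsilyl ether of 10 at the C7 oxygen, (1R,2S) | COc1ccc([C@@H](O[Si](C)(C)C)[C@H](C)Oc2c(OC)cc(/C=C/C(=O)OC)cc2OC)cc1OC | intermediate
10 | methyl (E)-3-(4-{[(1R,2S)-1-(3,4-dimethoxyphenyl)-1-hydroxypropan-2-yl]oxy}-3,5-dimethoxyphenyl)prop-2-enoate (erythro) | COc1ccc([C@@H](O)[C@H](C)Oc2c(OC)cc(/C=C/C(=O)OC)cc2OC)cc1OC | intermediate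
11 | (1R,2S)-1-(3,4-dimethoxyphenyl)-2-{4-[(E)-3-hydroxyprop-1-enyl]-2,6-dimethoxyphenoxy}propan-1-ol | COc1ccc([C@@H](O)[C@H](C)Oc2c(OC)cc(/C=C/CO)cc2OC)cc1OC | target

## Count and risks
Total step count: 4. Longest linear sequence: 4 (1 → 3 → 5 → 10 → 11); veratraldehyde 6 enters at step 3.

**Step 3 is the most likely to fail.**
- It is a new reaction. The possible failures are slow chlorine abstraction, protonation of 8 to the ethyl ether, pinacol coupling of 6, formation of the threo isomer, or low ee.
- The fallback sets out from 6 (with phenol 3) and comes back at 10. It makes the same C7–C8 bond from the opposite reversed-polarity partner.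
- Benzaldehyde lyase (thiamine diphosphate, MgSO4, phosphate buffer pH 7.5/DMSO, 30 °C) converts 6 into its enzyme-bound acyl anion. This adds to acetaldehyde to give (R)-1-(3,4-dimethoxyphenyl)-2-hydroxypropan-1-one F1.
- Mitsunobu etherification of F1 with 3 (PPh3, DIAD, THF, 0 °C) inverts C8. It gives methyl (E)-3-(4-{[(2S)-1-(3,4-dimethoxyphenyl)-1-oxopropan-2-yl]oxy}-3,5-dimethoxyphenyl)prop-2-enoate F2.
- Chelation-controlled reduction of F2 with Zn(BH4)2 (Et2O, −30 °C) delivers hydride from the C8–H side of the chelate and gives erythro 10.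

**Step 2 is the second most likely to fail.**
- The 2,6-disubstituted and rather acidic phenol may vinylate slowly or be O-acetylated by vinyl acetate.
- The fallback sets out from 3 and comes back at 5.
- Alkylation with 1,2-dibromoethane (K2CO3, DMF, 60 °C) gives methyl (E)-3-[4-(2-bromoethoxy)-3,5-dimethoxyphenyl]prop-2-enoate F3.
- E2 elimination of F3 (t-BuOK, THF, −20 °C to 0 °C) gives 5.

**Step 4 is the third most likely to fail.**
- The risks are partial conjugate reduction, or aluminium-assisted ionisation of the electron-rich benzylic alkoxide with loss of the C7 configuration.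
- The fallback sets out from 10 and comes back at 11.
- LiOH (THF/H2O, rt) gives (E)-3-(4-{[(1R,2S)-1-(3,4-dimethoxyphenyl)-1-hydroxypropan-2-yl]oxy}-3,5-dimethoxyphenyl)prop-2-enoic acid F4.
- Isobutyl chloroformate and N-methylmorpholine (THF, −15 °C) convert F4 into the isobutyl carbonic mixed anhydride of this acid F5.
- F5 is reduced in the same pot with NaBH4 (THF/H2O, 0 °C) to 11.

## Further compounds
F1 | step 3 | (R)-1-(3,4-dimethoxyphenyl)-2-hydroxypropan-1-one | COc1ccc(C(=O)[C@@H](C)O)cc1OC
F2 | step 3 | methyl (E)-3-(4-{[(2S)-1-(3,4-dimethoxyphenyl)-1-oxopropan-2-yl]oxy}-3,5-dimethoxyphenyl)prop-2-enoate | COc1ccc(C(=O)[C@H](C)Oc2c(OC)cc(/C=C/C(=O)OC)cc2OC)cc1OC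
F3 | step 2 | methyl (E)-3-[4-(2-bromoethoxy)-3,5-dimethoxyphenyl]prop-2-enoate | COC(=O)/C=C/c1cc(OC)c(OCCBr)c(OC)c1
F4 | step 4 | (E)-3-(4-{[(1R,2S)-1-(3,4-dimethoxyphenyl)-1-hydroxypropan-2-yl]oxy}-3,5-dimethoxyphenyl)prop-2-enoic acid | COc1ccc([C@@H](O)[C@H](C)Oc2c(OC)cc(/C=C/C(=O)O)cc2OC)cc1OC
F5 | step 4 | isobutyl carbonic mixed anhydride of acid F4 | COc1ccc([C@@H](O)[C@H](C)Oc2c(OC)cc(/C=C/C(=O)OC(=O)OCC(C)C)cc2OC)cc1OC
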